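Follow the starting material through time in two earlier runs: their charges of starting material and acid match, and their protic impurity differs.

all flasks: starting material 0.050 M
- winter: acid 0.50 mM; protic impurity 1.7 mM; run made earlier
- midnight: acid 0.50 mM; protic impurity 3.8 mM; run made earlier
- flask: acid 0.500 mM; protic impurity 2.50 mM; time 6.0 h

| run | time / h | starting material / % | target / % |
|---|---|---|---|
| winter | 0.500 | 75.6 | 19.7 |
| winter | 1.33 | 49.7 | 37.5 |
| winter | 3.00 | 22.6 | 42.2 |
| winter | 8.00 | 0.3 | 18.8 |
| midnight | 0.833 | 60.7 | 26.1 |
| midnight | 2.50 | 27.1 | 39.6 |
| midnight | 5.00 | 8.3 | 30.1 |
| midnight | 8.00 | 1.7 | 18.2 |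

(standard deviation of a reading: 1 percentage point)

* part of the starting material that has reacted at 6.0 h
* pH of the solution at 6.0 h

1. Here is the puzzle. The midnight run holds 2.24 times the impurity of the winter run, yet you see its starting material fall at nearly the same pace.

2. Take the natural logarithm of the ratio of two starting-material readings and divide it by the hours between them. Read off these scattered readings, the midnight run gives 0.477 h⁻¹ and the winter run 0.472 h⁻¹, which are nearly equal. Call this the fall constant k, the log ratio per hour. It is the slope of a pseudo-first-order decay, and a one-off loss before both readings cancels in the ratio.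

3. I assume that each impurity molecule removes one of starting material. As a fraction of the starting charge, that is 3.40% in the winter run and 7.60% in the midnight run, so on this assumption the impurity can differ while k does not.

4. In the new flask I reckon that the impurity takes 5.00% of the starting charge. Multiply what it spares by exp(−k·t), and I expect 5.41% left, so 94.6% reacted.

5. The forecast says 95% reacted, on the ground that “the flask should follow the same curve”, and it gives pH 3.32.

6. The flask gives 95.0% and pH 3.30, so the forecast holds.

    weak acid ⇌ conjugate base + acid, settled at all times (K = 1.30 × 10⁻⁸ M)
    starting material + acid → weak acid + acid + target (k = 16.0 M⁻¹ min⁻¹)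
    starting material → weak acid + target (k = 1.50 × 10⁻⁴ min⁻¹)
    target ⇌ isomer of the product (K = 16.0, k = 0.00570 min⁻¹)
    starting material + protic impurity → quenched substrate (k = 2.30 M⁻¹ min⁻¹)

At 1.30 h the flask uses starting material 790 times faster by the acid path than by the impurity path, and at 3.00 h the impurity path has >99.9% of its turnover up to 6.0 h behind it against 81% for the acid path. The same k gives 5.41% left against 5.0% in the flask at 6.00 h, and for the flask stopped at 2.5 h it gives 28.8% against the 28% that flask holds.

(The earlier runs and the new flask are calculated on assumed constants; the scatter is artificial.)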